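## Analysis of the target

The target 22 is a flavone: a 4H-chromen-4-one (ring A fused to the pyranone ring C) with a 3,4-dihydroxyphenyl ring B on C2. It has no stereocentre and is flat, so the problem is one of position, not of configuration. Ring A carries oxygen on four of its six carbons: O1 on C8a, free hydroxyls on C5 and C7, and between them the hydrogen sulfate on O6; only C8 bears hydrogen. The sensitive parts are the aryl sulfate monoester (ionic, cleaved by acid, awkward on silica), the catechol of ring B and the pyrogallol-like array of ring A (both easily oxidised in base and air), and the reducible C2=C3 bond. The synthesis is hard for two reasons. Of five phenolic oxygens exactly one, the most crowded, must carry sulfur. And ring A is a 1,2,3,5-tetraoxygenated benzene whose C4a must hold the carbonyl carbon C4 between two oxygenated carbons, which electrophilic acylation of a protected, acid-sensitive phenol delivers poorly. The plan rests on the fact that C8a (bearing O1) and C4a (bearing C4) are neighbours and that C4a is flanked on its other side by the oxygenated C5. This is the pattern left when an oxygen nucleophile and an acyl group add across an aryne that has one alkoxy group next to its triple bond. For O6 a second feature is used: C5, C6 and C7 form a locally symmetric trioxygenated unit, as in 1, whose middle oxygen differs from its neighbours in acidity.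

## Retrosynthetic reasoning

**Benzyl C–O bonds.** 22 is traced back, through its debenzylated salt 21, to the fully benzylated triethylammonium sulfate 20. The four O–CH2Ph bonds are cut last in the forward sense because an aryl sulfate survives neutral hydrogenolysis but not the acid that most other phenol protecting groups need. The fragile, ionic sulfate is then carried through one step only.

**O6–S bond.** 20 goes back to phenol 19, in which O6 is the only free hydroxyl. Cutting here, and not on a polyol, removes every question of site from the sulfation. The forward step only has to overcome the crowding of a hydroxyl between two benzyloxy groups.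

**O6 acetal.** 19 comes from 18, where O6 carries a methoxymethyl group. O6 needs a group that is orthogonal to benzyl, stable to organolithiums, fluoride and amines, and removable by mild acid before any sulfate is present.

**O1–C2 (ring C).** 18 is opened at O1–C2 to the o-hydroxyaryl ynone 16. The forward reaction must close in the 6-endo sense and not in the 5-exo sense. Passing through the amine adduct 17 secures this.

**C8a–O1 and C4a–C4 (key disconnection).** 16 is cut at both bonds that join ring A to the three-carbon bridge. This gives silyl triflate 9, the source of aryne 15, and acid 13, which reacts as its carboxylate 14. The cut is made here because the two bonds sit on neighbouring carbons and can be formed in one operation. The two halves are of similar size and already carry all five oxygens in differentiated form. Cutting C4a–C4 alone would mean a Friedel–Crafts or Fries acylation under Lewis acid, which the acetal on O6 and the benzyl ether on O5 would not tolerate. The forward step has to put oxygen on C8a and the acyl carbon on C4a, and leave the alkyne untouched.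

**C–Si and O–S bonds of 9.** 9 goes back through lithium phenoxide 8 and silyl ether 7 to bromophenol 6, and 6 to phenol 5. Because 5 is symmetric, its two free ring positions are equivalent and only one monobromide can form. The bromine marks the carbon that becomes C4a.

**Aryl C–O bond of 5.** 5 comes from aldehyde 3 through formate 4 by aryl migration. A trioxygenated benzaldehyde is at hand, whereas the tetraoxygenated phenol is not.

**Ether bonds of 3.** 3 goes back to 2 and then to 1. The central hydroxyl of 1 is singled out by its acidity before the two flanking ones are benzylated. This one step decides which oxygen will carry the sulfate.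

**Acid 13.** 13 comes from acetylide 12 by carboxylation, 12 from dibromoalkene 11, and 11 from aldehyde 10. This is a one-carbon homologation that builds the alkyne and the carboxyl group in two steps.

## Alternatives that were turned down

**Alternative 1:** Cyclic sulfate across O6 and O7.
- Disconnection: the S–O7 bond of a five-membered cyclic sulfate bridging O6 and O7, and behind it both S–O bonds, back to a ring A triol.
- Forward key step: the 5,6,7-triol with ring B esterified, 5,6,7-trihydroxy-3',4'-bis(pivaloyloxy)flavone A2, is treated with sulfuryl chloride and pyridine. The chelated O5–H stays out, and O6 and O7 are tied into the dioxathiole dioxide A1. Hydrolysis at sulfur should then expel the O7 phenoxide, which is conjugated with the C4 carbonyl through C4a, and leave sulfur on O6.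
- For: ring A needs no protecting group. The molecule's own properties do the differentiation, and the later deprotection is base only, which an aryl sulfate tolerates. Counted from the finished flavone core, this endgame is shorter than the chosen one.
- Against: the site of sulfur rests on a rate difference between two phenoxide leaving groups of one catechol. Any leakage gives the 7-sulfate, with the same charge and nearly the same polarity. Sulfuryl chloride also chlorinates electron-rich rings, and C8 of a free triol is the most nucleophilic carbon present. The free triol is oxidised easily in pyridine. A second hydrolysis at sulfur would remove the sulfate altogether. A2 itself needs ring B acylated while three ring A hydroxyls stay free, which costs a protecting-group sequence anyway.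
- Comparison: the chosen route is longer at the end, but it places sulfur on the only free hydroxyl, and that position is fixed in step 1.

**Alternative 2:** Anodic phenol oxidation closes ring C at C8a.
- Disconnection: the C8a–O1 bond, by oxidative C–H/O–H coupling, back to the diketone A4, 1-[2,4-bis(benzyloxy)-3-hydroxyphenyl]-3-[3,4-bis(benzyloxy)phenyl]propane-1,3-dione.
- Forward key step: A4 is oxidised at a carbon anode in a fluorinated alcohol. The phenol on C6 gives a phenoxonium ion, and the enol oxygen attacks the para carbon C8a. Loss of a proton gives A3, 5,7,3',4'-tetrakis(benzyloxy)-6-hydroxyflavone, which is the same compound as 19.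
- For: it arrives directly at 19 with O6 free and nothing to unmask. It needs no oxidant, no cryogenic organolithium chemistry and no silyl triflate, and ring A can come from a cheap acetophenone that already has three adjacent oxygens. In step count it is stronger than the chosen route.
- Against: A3 is a hydroquinone monoether, since O6–H is para to O1. It is therefore easier to oxidise than A4, so the product is consumed as it forms. C8a lies ortho to the electron-withdrawing aroyl group, the worst place for positive charge. Ipso attack at a benzyloxy carbon with loss of benzyl is a competing channel. The catechol diether of ring B, the benzyl groups and the enol are further electrophores. Leaving the middle hydroxyl of the acetophenone free while benzylating the chelated ortho hydroxyl is the same differentiation problem, unsolved. The coupling has no counterpart on this substrate class.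
- Comparison: the chosen strategy keeps every ring A oxygen protected until it is needed and builds the same bond by a known insertion with predictable orientation.

**Alternative 3:** Ferrier carbocyclization builds ring A from a sugar.
- Disconnection: the ring A carbons are taken from a 2-deoxy sugar, and the C4a–C8a bond is cut as an intramolecular aldol.
- Forward key step: the enopyranoside A6, methyl 4-O-benzoyl-3-O-benzyl-2,6-dideoxy-α-D-threo-hex-5-enopyranoside, reacts with a catalytic amount of Hg(OCOCF3)2 in aqueous acetone. Oxymercuration, ring opening and aldol closure give A5, (2S,3R)-2-(benzoyloxy)-3-(benzyloxy)-5-hydroxycyclohexan-1-one, with the carbinol centre as formed.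
- For: the reaction is very reliable. The oxygens arrive differentiated from the sugar: O6 as benzoate, O7 as benzyl ether, O5 as ketone and the C8a oxygen as carbinol. After oxidation of the carbinol, C4a would be the doubly activated carbon of a 1,3-dione, so C-acylation would be regiospecific. On innate oxygen differentiation it is stronger than the chosen route.
- Against: the target is achiral and aromatic, so two defined stereocentres and a third new one are made only to be erased. In A5 both the carbinol and the benzyloxy group are β to the ketone, so the ring tends to lose exactly the oxygens it must keep on the way to the arene. A mercury salt is needed. The sugar manipulations before the key step, then oxidation, aromatisation, acylation, ring C closure and the same endgame add up to far more steps.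
- Comparison: the chosen route buys ring A as an arene and spends its steps only on differentiation and on the two bonds to ring C.

Key step: step 9

Assumption: the target is taken as the free hydrogen sulfate as drawn; it is set free from its triethylammonium salt only at the very end and would be kept cold, since aryl hydrogen sulfates hydrolyse under their own acidity.

## Route

Step 1
Reactants: 1 3,4,5-trihydroxybenzaldehyde
Product: 2 3,5-dihydroxy-4-(methoxymethoxy)benzaldehyde
Conditions: MOMCl (1.0 equiv), K2CO3 (1.0 equiv), acetone, 0 °C to rt
Reagents that add atoms: chloromethyl methyl ether, COCCl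
Why: Regioselective Williamson-type O-alkylation; the 4-hydroxyl, para to the formyl group and flanked by two hydrogen-bond donors, is the most acidic, so with one equivalent of base the 4-phenoxide is the populated anion and should be the one alkylated.

Step 2
Reactants: 2 3,5-dihydroxy-4-(methoxymethoxy)benzaldehyde
Product: 3 3,5-bis(benzyloxy)-4-(methoxymethoxy)benzaldehyde
Conditions: BnBr (2.4 equiv), K2CO3 (3 equiv), DMF, 50 °C
Reagents that add atoms: benzyl bromide, BrCc1ccccc1
Why: Williamson etherification of the two equivalent remaining phenols; the acetal and the aldehyde are inert to carbonate.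

Step 3
Reactants: 3 3,5-bis(benzyloxy)-4-(methoxymethoxy)benzaldehyde
Product: 5 3,5-bis(benzyloxy)-4-(methoxymethoxy)phenol, via aryl formate 4 (not isolated)
Conditions: mCPBA (1.3 equiv), CH2Cl2, 0 °C to rt; then K2CO3 (0.2 equiv), MeOH, rt, under N2
Reagents that add atoms: 3-chloroperoxybenzoic acid, OOC(=O)c1cccc(Cl)c1
Why: Baeyer–Villiger oxidation; the electron-rich trialkoxyaryl group migrates in preference to hydride to give formate 4, which methanol cleaves to the phenol; benzyl ethers and the acetal are not affected by the peracid or by 3-chlorobenzoic acid in CH2Cl2.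

Step 4
Reactants: 5 3,5-bis(benzyloxy)-4-(methoxymethoxy)phenol
Product: 6 3,5-bis(benzyloxy)-2-bromo-4-(methoxymethoxy)phenol
Conditions: NBS (1.0 equiv), CH2Cl2, −78 to 0 °C
Reagents that add atoms: N-bromosuccinimide, O=C1CCC(=O)N1Br
Why: Electrophilic aromatic bromination ortho to the phenol; 5 is symmetric, so its two free positions are equivalent and one equivalent of NBS at low temperature should give a single monobromide.

Step 5
Reactants: 6 3,5-bis(benzyloxy)-2-bromo-4-(methoxymethoxy)phenol
Product: 7 [3,5-bis(benzyloxy)-2-bromo-4-(methoxymethoxy)phenoxy]trimethylsilane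
Conditions: (Me3Si)2NH (1.5 equiv), THF, 70 °C; concentration, used crude
Reagents that add atoms: hexamethyldisilazane, C[Si](C)(C)N[Si](C)(C)C
Why: O-silylation of a phenol by hexamethyldisilazane, driven by loss of ammonia; no acid or base strong enough to touch the ethers is present.

Step 6
Reactants: 7 [3,5-bis(benzyloxy)-2-bromo-4-(methoxymethoxy)phenoxy]trimethylsilane
Product: 9 3,5-bis(benzyloxy)-4-(methoxymethoxy)-2-(trimethylsilyl)phenyl trifluoromethanesulfonate, via lithium phenoxide 8 (not isolated)
Conditions: n-BuLi (1.1 equiv), THF, −78 °C; then Tf2O (1.2 equiv), −78 to 0 °C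
Reagents that add atoms: trifluoromethanesulfonic anhydride, O=S(=O)(OS(=O)(=O)C(F)(F)F)C(F)(F)F
Why: Bromine–lithium exchange followed by retro-Brook (O to C) silyl migration gives the 2-silyl phenoxide 8, which is triflated in the same flask; exchange at −78 °C is faster than benzylic deprotonation, and the phenoxide takes up the anhydride before the acetal can be activated.

Step 7
Reactants: 10 3,4-bis(benzyloxy)benzaldehyde
Product: 11 1,2-bis(benzyloxy)-4-(2,2-dibromoethenyl)benzene
Conditions: CBr4 (2 equiv), PPh3 (4 equiv), CH2Cl2, 0 °C
Reagents that add atoms: carbon tetrabromide, BrC(Br)(Br)Br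
Why: First stage of the Corey–Fuchs homologation; Wittig-type olefination of the aldehyde by the dibromomethylene ylide formed from CBr4 and PPh3.

Step 8
Reactants: 11 1,2-bis(benzyloxy)-4-(2,2-dibromoethenyl)benzene
Product: 13 3-[3,4-bis(benzyloxy)phenyl]prop-2-ynoic acid, via lithium acetylide 12 (not isolated)
Conditions: n-BuLi (2.1 equiv), THF, −78 °C; CO2 (g), −78 °C to rt; aq. HCl
Reagents that add atoms: carbon dioxide, O=C=O
Why: Second stage of the Corey–Fuchs sequence; bromine–lithium exchange, 1,2-shift with loss of LiBr and deprotonation give acetylide 12, which is carboxylated; the benzyl ethers are stable to n-BuLi at −78 °C.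

Step 9
Reactants: 9 3,5-bis(benzyloxy)-4-(methoxymethoxy)-2-(trimethylsilyl)phenyl trifluoromethanesulfonate; 13 3-[3,4-bis(benzyloxy)phenyl]prop-2-ynoic acid
Product: 16 1-[2,4-bis(benzyloxy)-6-hydroxy-3-(methoxymethoxy)phenyl]-3-[3,4-bis(benzyloxy)phenyl]prop-2-yn-1-one, via sodium carboxylate 14 (not isolated), via aryne 15 (not isolated)
Conditions: 13 (1.5 equiv), NaH (1.5 equiv), THF, 0 °C; then 9 (1.0 equiv), CsF (3 equiv), THF, 50 °C; AcOH, 0 °C
Reagents that add atoms: none
Why: Fluoride removes the trimethylsilyl group of 9 and triflate leaves, releasing aryne 15; the carboxylate oxygen of 14 adds to the aryne carbon remote from the C5 benzyloxy group (the future C8a), because the aryne is distorted so that this carbon is the more electrophilic one and the developing aryl anion then sits on C4a beside the inductively withdrawing C5 oxygen. That anion attacks the ester carbonyl two atoms away through a four-membered alkoxide, whose opening gives the phenoxide of 16, so that C8a–O1 and C4a–C4 are formed and the acyl group has moved from oxygen to carbon. The closest known reaction type is the fluoride-induced insertion of arynes into the C–O bond of carboxylic acids to give o-hydroxyaryl ketones, which includes arylpropiolic acids. No ring is closed and no stereocentre is formed. Three selectivities are needed: the orientation of addition, secured by the single alkoxy group that flanks the triple bond (C8 carries hydrogen, and the oxygens on C6 and C7 do not flank it); acyl transfer in place of protonation of the aryl anion, secured by forming the carboxylate with NaH beforehand so that neither the acid proton nor HF is present; and attack on the carbonyl carbon in place of addition to the alkyne, secured by the preferred ester conformation, which turns the alkyne away from the anion. The phenoxide of 16 is held as a chelate between the C8a oxygen and the carbonyl oxygen, a geometry that points the alkyne away from that oxygen, and the cold acetic acid quench should deliver the open ynone.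

Step 10
Reactants: 16 1-[2,4-bis(benzyloxy)-6-hydroxy-3-(methoxymethoxy)phenyl]-3-[3,4-bis(benzyloxy)phenyl]prop-2-yn-1-one
Product: 18 5,7-bis(benzyloxy)-2-[3,4-bis(benzyloxy)phenyl]-6-(methoxymethoxy)-4H-chromen-4-one, via enaminone 17 (not isolated)
Conditions: Et2NH (5 equiv), EtOH, 70 °C
Reagents that add atoms: none
Why: Conjugate addition of diethylamine to the ynone gives enaminone 17, and the phenol oxygen then adds to the same carbon and expels the amine (6-endo-trig addition–elimination); the 5-exo closure to a benzofuranone needs the free ynone as acceptor, which the amine has removed, so only the six-membered ring should form.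

Step 11
Reactants: 18 5,7-bis(benzyloxy)-2-[3,4-bis(benzyloxy)phenyl]-6-(methoxymethoxy)-4H-chromen-4-one
Product: 19 5,7-bis(benzyloxy)-2-[3,4-bis(benzyloxy)phenyl]-6-hydroxy-4H-chromen-4-one
Conditions: HCl (0.5 M), MeOH/THF 1:1, 40 °C
Reagents that add atoms: none
Why: Acid-catalysed transacetalisation of the methoxymethyl ether to methanol; dilute acid at 40 °C is well below what cleaves aryl benzyl ethers, including the chelation-activated one on O5.

Step 12
Reactants: 19 5,7-bis(benzyloxy)-2-[3,4-bis(benzyloxy)phenyl]-6-hydroxy-4H-chromen-4-one
Product: 20 triethylammonium 5,7-bis(benzyloxy)-2-[3,4-bis(benzyloxy)phenyl]-4-oxo-4H-chromen-6-yl sulfate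
Conditions: SO3·NEt3 (5 equiv), Et3N (2 equiv), DMF, 60 °C
Reagents that add atoms: sulfur trioxide–triethylamine complex, CC[N+](CC)(CC)S(=O)(=O)[O-]
Why: O-sulfation of a phenol by transfer of SO3 from its amine complex; O6 is the only free hydroxyl, so the site is fixed, and the product stays as its triethylammonium salt, which is soluble in organic solvents and buffered against acid.

Step 13
Reactants: 20 triethylammonium 5,7-bis(benzyloxy)-2-[3,4-bis(benzyloxy)phenyl]-4-oxo-4H-chromen-6-yl sulfate
Product: 22 2-(3,4-dihydroxyphenyl)-5,7-dihydroxy-4-oxo-4H-chromen-6-yl hydrogen sulfate, via triethylammonium salt 21 (not isolated)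
Conditions: H2 (1 atm), 10% Pd/C, THF/MeOH, rt; filtration; Dowex 50W-X8 (H+ form), MeOH/H2O, 0 °C; freeze-drying
Reagents that add atoms: none
Why: Hydrogenolysis of the four aryl benzyl ethers under neutral conditions, which an aryl sulfate salt tolerates, then cation exchange to the free acid; the C2=C3 bond is part of a vinylogous ester and should survive at 1 atm if the reaction is stopped when the benzyl groups are gone.

## Compound list

1 | 3,4,5-trihydroxybenzaldehyde | O=Cc1cc(O)c(O)c(O)c1 | starting material
2 | 3,5-dihydroxy-4-(methoxymethoxy)benzaldehyde | COCOc1c(O)cc(C=O)cc1O | intermediate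
3 | 3,5-bis(benzyloxy)-4-(methoxymethoxy)benzaldehyde | COCOc1c(OCc2ccccc2)cc(C=O)cc1OCc1ccccc1 | intermediate
4 | 3,5-bis(benzyloxy)-4-(methoxymethoxy)phenyl formate | COCOc1c(OCc2ccccc2)cc(OC=O)cc1OCc1ccccc1 | intermediate
5 | 3,5-bis(benzyloxy)-4-(methoxymethoxy)phenol | COCOc1c(OCc2ccccc2)cc(O)cc1OCc1ccccc1 | intermediate
6 | 3,5-bis(benzyloxy)-2-bromo-4-(methoxymethoxy)phenol | COCOc1c(OCc2ccccc2)cc(O)c(Br)c1OCc1ccccc1 | intermediate
7 | [3,5-bis(benzyloxy)-2-bromo-4-(methoxymethoxy)phenoxy]trimethylsilane | COCOc1c(OCc2ccccc2)cc(O[Si](C)(C)C)c(Br)c1OCc1ccccc1 | intermediate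
8 | lithium 3,5-bis(benzyloxy)-4-(methoxymethoxy)-2-(trimethylsilyl)phenoxide | COCOc1c(OCc2ccccc2)cc([O-])c([Si](C)(C)C)c1OCc1ccccc1.[Li+] | intermediate
9 | 3,5-bis(benzyloxy)-4-(methoxymethoxy)-2-(trimethylsilyl)phenyl trifluoromethanesulfonate | C[Si](C)(C)c1c(OS(=O)(=O)C(F)(F)F)cc(OCc2ccccc2)c(OCOC)c1OCc1ccccc1 | intermediate
10 | 3,4-bis(benzyloxy)benzaldehyde | O=Cc1ccc(OCc2ccccc2)c(OCc2ccccc2)c1 | starting material
11 | 1,2-bis(benzyloxy)-4-(2,2-dibromoethenyl)benzene | BrC(Br)=Cc1ccc(OCc2ccccc2)c(OCc2ccccc2)c1 | intermediate
12 | lithium 2-[3,4-bis(benzyloxy)phenyl]ethyn-1-ide | [Li+].[C-]#Cc1ccc(OCc2ccccc2)c(OCc2ccccc2)c1 | intermediate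
13 | 3-[3,4-bis(benzyloxy)phenyl]prop-2-ynoic acid | OC(=O)C#Cc1ccc(OCc2ccccc2)c(OCc2ccccc2)c1 | intermediate
14 | sodium 3-[3,4-bis(benzyloxy)phenyl]prop-2-ynoate | [Na+].[O-]C(=O)C#Cc1ccc(OCc2ccccc2)c(OCc2ccccc2)c1 | intermediate
15 | 3,5-bis(benzyloxy)-4-(methoxymethoxy)-1,2-didehydrobenzene (aryne) | COCOC1=C(OCc2ccccc2)C#CC=C1OCc1ccccc1 | intermediate
16 | 1-[2,4-bis(benzyloxy)-6-hydroxy-3-(methoxymethoxy)phenyl]-3-[3,4-bis(benzyloxy)phenyl]prop-2-yn-1-one | O=C(C#Cc1ccc(OCc2ccccc2)c(OCc2ccccc2)c1)c1c(O)cc(OCc2ccccc2)c(OCOC)c1OCc1ccccc1 | intermediate
17 | (E)-1-[2,4-bis(benzyloxy)-6-hydroxy-3-(methoxymethoxy)phenyl]-3-[3,4-bis(benzyloxy)phenyl]-3-(diethylamino)prop-2-en-1-one | CCN(CC)/C(=C/C(=O)c1c(O)cc(OCc2ccccc2)c(OCOC)c1OCc1ccccc1)c1ccc(OCc2ccccc2)c(OCc2ccccc2)c1 | intermediate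
18 | 5,7-bis(benzyloxy)-2-[3,4-bis(benzyloxy)phenyl]-6-(methoxymethoxy)-4H-chromen-4-one | O=c1cc(-c2ccc(OCc3ccccc3)c(OCc3ccccc3)c2)oc2cc(OCc3ccccc3)c(OCOC)c(OCc3ccccc3)c12 | intermediate
19 | 5,7-bis(benzyloxy)-2-[3,4-bis(benzyloxy)phenyl]-6-hydroxy-4H-chromen-4-one | O=c1cc(-c2ccc(OCc3ccccc3)c(OCc3ccccc3)c2)oc2cc(OCc3ccccc3)c(O)c(OCc3ccccc3)c12 | intermediate
20 | triethylammonium 5,7-bis(benzyloxy)-2-[3,4-bis(benzyloxy)phenyl]-4-oxo-4H-chromen-6-yl sulfate | O=c1cc(-c2ccc(OCc3ccccc3)c(OCc3ccccc3)c2)oc2cc(OCc3ccccc3)c(OS(=O)(=O)[O-])c(OCc3ccccc3)c12.CC[NH+](CC)CC | intermediate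
21 | triethylammonium 2-(3,4-dihydroxyphenyl)-5,7-dihydroxy-4-oxo-4H-chromen-6-yl sulfate | O=c1cc(-c2ccc(O)c(O)c2)oc2cc(O)c(OS(=O)(=O)[O-])c(O)c12.CC[NH+](CC)CC | intermediate
22 | 2-(3,4-dihydroxyphenyl)-5,7-dihydroxy-4-oxo-4H-chromen-6-yl hydrogen sulfate | O=c1cc(-c2ccc(O)c(O)c2)oc2cc(O)c(OS(=O)(=O)O)c(O)c12 | target

## Step count and least certain steps

Total step count: 13. Longest linear sequence: 11 steps (steps 1–6 and 9–13); acid 13 is made in a side branch of 2 steps (steps 7–8).

**Step 9 (key step).** Three processes could undo it:
- Protonation of the aryl anion before the acyl group has moved. This would end the sequence at simple O-arylation, and it is the reason for removing the acid proton with NaH.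
- Ring closure of the ynone phenoxide in the warm flask. The part that closes in the 5-exo sense is lost; the part that closes 6-endo is 18 and can be carried on.
- Addition of the product phenoxide to a second aryne. Keeping 9 as the limiting partner guards against this.

Fallback: set out from 6 and 13 and make the same o-acyloxy aryl anion without an aryne. Esterification (N,N'-dicyclohexylcarbodiimide, catalytic DMAP, CH2Cl2, 0 °C) gives 3,5-bis(benzyloxy)-2-bromo-4-(methoxymethoxy)phenyl 3-[3,4-bis(benzyloxy)phenyl]prop-2-ynoate F1. Bromine–lithium exchange with t-BuLi (2.1 equiv, THF, −100 °C) then triggers the anionic Fries shift of the acyl group from oxygen to carbon, and after an acetic acid quench the route is rejoined at 16.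

**Step 1.** Alkylation may spread to the flanking hydroxyls or go twice, because the more acidic 4-phenoxide is also the less nucleophilic and the more hindered one. Fallback: from 1, exhaustive benzylation (BnBr, K2CO3, DMF) gives 3,4,5-tris(benzyloxy)benzaldehyde F2. Its central benzyl group is then removed by SN2 attack of NaSEt in DMF at 80 °C. This ether is twisted out of the ring plane and releases the best leaving group, the phenoxide conjugated with the formyl group, to give 3,5-bis(benzyloxy)-4-hydroxybenzaldehyde F3. Acetal formation with MOMCl and i-Pr2NEt rejoins the route at 3.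

**Step 11.** The acid may also cleave the benzyl ether on O5, which is activated by chelation to the C4 carbonyl, before the acetal is fully removed. Fallback: make this loss deliberate. From 18, conc. HCl in AcOH at 60 °C removes both the acetal and the 5-O-benzyl group to give 7-(benzyloxy)-2-[3,4-bis(benzyloxy)phenyl]-5,6-dihydroxy-4H-chromen-4-one F4. Its 5-hydroxyl is locked in a hydrogen bond to the carbonyl and should not take up SO3, so SO3·NEt3 in DMF should give triethylammonium 7-(benzyloxy)-2-[3,4-bis(benzyloxy)phenyl]-5-hydroxy-4-oxo-4H-chromen-6-yl sulfate F5. Hydrogenolysis (H2, Pd/C) rejoins the route at 21.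

**Step 12.** Transfer of SO3 to a hydroxyl crowded by two benzyloxy groups may stall, and the ionic product may lose sulfate during purification. Fallback: from 19, use a sulfonyl chloride-type electrophile in place of SO3 transfer. 2,2,2-Trichloroethyl chlorosulfate with DMAP and Et3N in THF gives the neutral, chromatographable diester 5,7-bis(benzyloxy)-2-[3,4-bis(benzyloxy)phenyl]-4-oxo-4H-chromen-6-yl 2,2,2-trichloroethyl sulfate F6. Pd/C with HCO2NH4 in MeOH removes the trichloroethyl group by reductive fragmentation and the benzyl ethers by transfer hydrogenolysis, giving ammonium 2-(3,4-dihydroxyphenyl)-5,7-dihydroxy-4-oxo-4H-chromen-6-yl sulfate F7. Cation exchange (Dowex 50W, H+ form) rejoins the route at 22.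

## Further compounds

F1 | step 9 | 3,5-bis(benzyloxy)-2-bromo-4-(methoxymethoxy)phenyl 3-[3,4-bis(benzyloxy)phenyl]prop-2-ynoate | O=C(C#Cc1ccc(OCc2ccccc2)c(OCc2ccccc2)c1)Oc1cc(OCc2ccccc2)c(OCOC)c(OCc2ccccc2)c1Br
F2 | step 1 | 3,4,5-tris(benzyloxy)benzaldehyde | O=Cc1cc(OCc2ccccc2)c(OCc2ccccc2)c(OCc2ccccc2)c1
F3 | step 1 | 3,5-bis(benzyloxy)-4-hydroxybenzaldehyde | O=Cc1cc(OCc2ccccc2)c(O)c(OCc2ccccc2)c1
F4 | step 11 | 7-(benzyloxy)-2-[3,4-bis(benzyloxy)phenyl]-5,6-dihydroxy-4H-chromen-4-one | O=c1cc(-c2ccc(OCc3ccccc3)c(OCc3ccccc3)c2)oc2cc(OCc3ccccc3)c(O)c(O)c12
F5 | step 11 | triethylammonium 7-(benzyloxy)-2-[3,4-bis(benzyloxy)phenyl]-5-hydroxy-4-oxo-4H-chromen-6-yl sulfate | O=c1cc(-c2ccc(OCc3ccccc3)c(OCc3ccccc3)c2)oc2cc(OCc3ccccc3)c(OS(=O)(=O)[O-])c(O)c12.CC[NH+](CC)CC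
F6 | step 12 | 5,7-bis(benzyloxy)-2-[3,4-bis(benzyloxy)phenyl]-4-oxo-4H-chromen-6-yl 2,2,2-trichloroethyl sulfate | O=c1cc(-c2ccc(OCc3ccccc3)c(OCc3ccccc3)c2)oc2cc(OCc3ccccc3)c(OS(=O)(=O)OCC(Cl)(Cl)Cl)c(OCc3ccccc3)c12
F7 | step 12 | ammonium 2-(3,4-dihydroxyphenyl)-5,7-dihydroxy-4-oxo-4H-chromen-6-yl sulfate | O=c1cc(-c2ccc(O)c(O)c2)oc2cc(O)c(OS(=O)(=O)[O-])c(O)c12.[NH4+]
A1 | alternative 1 | 5-hydroxy-3',4'-bis(pivaloyloxy)flavone 6,7-cyclic sulfate | O=c1cc(-c2ccc(OC(=O)C(C)(C)C)c(OC(=O)C(C)(C)C)c2)oc2cc3OS(=O)(=O)Oc3c(O)c12
A2 | alternative 1 | 5,6,7-trihydroxy-3',4'-bis(pivaloyloxy)flavone | O=c1cc(-c2ccc(OC(=O)C(C)(C)C)c(OC(=O)C(C)(C)C)c2)oc2cc(O)c(O)c(O)c12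
A3 | alternative 2 | 5,7,3',4'-tetrakis(benzyloxy)-6-hydroxyflavone | O=c1cc(-c2ccc(OCc3ccccc3)c(OCc3ccccc3)c2)oc2cc(OCc3ccccc3)c(O)c(OCc3ccccc3)c12
A4 | alternative 2 | 1-[2,4-bis(benzyloxy)-3-hydroxyphenyl]-3-[3,4-bis(benzyloxy)phenyl]propane-1,3-dione | O=C(CC(=O)c1ccc(OCc2ccccc2)c(OCc2ccccc2)c1)c1ccc(OCc2ccccc2)c(O)c1OCc1ccccc1
A5 | alternative 3 | (2S,3R)-2-(benzoyloxy)-3-(benzyloxy)-5-hydroxycyclohexan-1-one (carbinol centre as formed) | O=C1[C@@H](OC(=O)c2ccccc2)[C@H](OCc2ccccc2)CC(O)C1
A6 | alternative 3 | methyl 4-O-benzoyl-3-O-benzyl-2,6-dideoxy-α-D-threo-hex-5-enopyranoside | C=C1[C@H]([C@@H](C[C@H](O1)OC)OCc1ccccc1)OC(=O)c1ccccc1
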